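- elm: starting material 2 M; reagent in the second phase 1.5 equiv; the very flask that is asked about, followed so far
- flask: starting material 2.0 M; reagent in the second phase 1.50 equiv; time 3.0 h; volume of the second phase over the first 2.0
- elm (time / min: target / %, starting material / %): 3.00: 1.2, 99.6; 8.00: 3.6, 96.8; 15.0: 6.8, 91.5; 25.0: 11.8, 85.9; 30.0: 12.9, 83.8; 40.0: 16.7, 77.7; 50.0: 20.5, 72.6

(scatter of a reading: 0.5 percentage points)
- the target standing at 3.0 h, as a percentage of the starting material charged
- the change that raises the amount of target at 3.0 h, in percent of the starting material charged most ("none" if none brings more than 2 percentage points) (east / north-west / none)
- amount of target at 3.0 h, in percent of the starting material charged, after north-west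
- in the second phase: reagent in the second phase; everything else is in the first
- charges count per volume of the first phase; a concentration in a rate is the amount of a species over the volume of its own phase; every rate counts per litre of the first phase
- steps that have been proposed: starting material + reagent in the reaction phase -> target; target -> over-reaction product; reagent in the reaction phase <-> reagent in the second phase
- the earlier runs hold the two phases in the same ratio of volumes as the flask asked about

Amounts came first: the flask carried 1.50 equiv of reagent in the second phase, and I asked which concentration set the order of the rate. My first guess was starting material. But from 25.0 min to 50.0 min the elm run lost 94.3% of what it had lost up to 25.0 min, and a rate following starting material gives 85.9%, so the ratio read from the elm run was higher than that. With a scatter of 0.5 percentage points this is thin, but I went on. I took reagent in the reaction phase as a small steady pool (a quasi-steady-state intermediate), the crossing as the rate-limiting step, and the rate as pseudo-first-order in the stock in the second phase.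

One reagent goes per starting material, so the elm reading at 50.0 min gave 0.00403 min⁻¹, the fraction of the remaining stock crossing per minute, my emptying constant. That put starting material at 22.6% after 3.0 h. But consumed is not target: the elm run at 50.0 min fell short by 6.90%. Set against a triangle of target over time, this read as a drain constant of 0.0135 min⁻¹, a rough figure. Feed and drain together gave me 25.4% of target.

Did the changes gain? A faster feed ends sooner, so I reckoned two legs, feed and then pure drain. North-west doubles the constant: starting material out at 2.27 h, target 21.6%. East doubles the feed at the same constant: out at 1.68 h, target 18.0%. Both stood lower than my flask figure, so I chose none.

The forecast gave 25%, none and, higher than mine, 26% after north-west: “The timing is past the peak.” The flask gave 24.6% and none, with east at −5.3 points, north-west at −0.91 points, and 23.7% after north-west.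

    starting material + reagent in the reaction phase → target (k = 0.240 M⁻¹ min⁻¹)
    target → over-reaction product (k = 0.0136 min⁻¹)
    reagent in the reaction phase ⇌ reagent in the second phase, rate k3*([reagent in the reaction phase] - [reagent in the second phase]/K3) per volume of the first phase (partition coefficient = 1.40, kL = 0.0123 min⁻¹)

The flask stands at 24.6% of target because of the path from target to over-reaction product: with that path taken away, the same run gives 76.9%, and as it is, over-reaction product holds 52.3% by then. The emptying constant leaves 48.4% of the stock at 3.00 h, and the flask holds 47.2%. For the same flask read at 5.0 h, the constant has starting material out at 4.54 h and target drained to 13.6%; that neighbour holds 2.51% of starting material and 13.5% of target.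

(The readings were generated by integration from invented constants; scatter was added.)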